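**Retrosynthetic overview**

1. Target 26 ← methylation at C8 (ring A loses its aromaticity) of the acylphloroglucinol chromene 25 ← acylation at C6 of chromene 18 with the Weinreb amide 21 of (R)-2-methylbutanoic acid; the C8 methyl of 18 is the reduced formyl carbon of 16.
2. Key disconnection: the aryl ether bond O1–C8a of ring B (O1–C2–C3=C4–C4a=C8a). The route rests on the cis C3=C4 double bond of ring B, which holds the oxygen on the quaternary C2 beside C8a of ring A. While ring A is still a benzene carrying fluorine at C8a and a formyl group at C8, the C2 alkoxide can displace fluoride and close ring B (16 ← 13).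
3. 13 ← cis-semihydrogenation ← Sonogashira coupling of aryl iodide 6 with (R)-alkynol 11. 11 ← geraniol (Sharpless epoxidation fixes the future C2; chloride; base fragmentation). 6 ← 1-fluoro-3,5-dimethoxybenzene (formylation, iodination, exchange of the methyl ethers for methoxymethyl ethers).
4. Ring order: ring A is bought as a benzene, ring B is closed in step 10, ring A is dearomatised in step 16. The phenol oxygens travel as methoxymethyl ethers so that dilute acid frees them at the end, beside the allylic aryl ether and the side-chain alkene.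

Key step: step 10

Remark: the target is drawn as one hydrogen-bonded enol tautomer of an acylated cyclic 1,3-dione; the route is taken to deliver the compound in that tautomeric form.

**Step 1**
Reactants: 1 1-fluoro-3,5-dimethoxybenzene
Product: 3 2-fluoro-4,6-dimethoxybenzaldehyde, via iminium salt 2 (not isolated)
Conditions: POCl3, DMF, 0 → 70 °C; then ice-water
Reagents that add atoms: N,N-dimethylformamide CN(C)C=O; water O
Why: Vilsmeier–Haack formylation should attack the carbon para to one methoxy group and ortho to fluorine rather than the more hindered carbon between the two methoxy groups, and hydrolysis of iminium salt 2 gives the aldehyde.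

**Step 2**
Reactants: 3 2-fluoro-4,6-dimethoxybenzaldehyde
Product: 4 2-fluoro-3-iodo-4,6-dimethoxybenzaldehyde
Conditions: NIS, TFA (cat.), MeCN, rt → 50 °C
Reagents that add atoms: N-iodosuccinimide O=C1CCC(=O)N1I
Why: Electrophilic aromatic iodination should go to C3, which is para to the C6 methoxy group, ortho to the C4 methoxy group and flanked by the small fluorine, rather than to C5 between two methoxy groups.

**Step 3**
Reactants: 4 2-fluoro-3-iodo-4,6-dimethoxybenzaldehyde
Product: 5 2-fluoro-4,6-dihydroxy-3-iodobenzaldehyde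
Conditions: BBr3, CH2Cl2, −78 °C → rt; then H2O
Reagents that add atoms: none
Why: Lewis-acid cleavage of both aryl methyl ethers is done here, where nothing acid-labile is present, so that the two oxygens can be re-masked with groups removable by dilute acid; the C–F and C–I bonds survive and the formyl group is recovered on aqueous work-up.

**Step 4**
Reactants: 5 2-fluoro-4,6-dihydroxy-3-iodobenzaldehyde
Product: 6 2-fluoro-3-iodo-4,6-bis(methoxymethoxy)benzaldehyde
Conditions: MOMCl, iPr2NEt, CH2Cl2, 0 °C → reflux
Reagents that add atoms: chloromethyl methyl ether COCCl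
Why: O-alkylation of both phenols with the chloromethyl ether gives the bis-acetal; the hydroxyl hydrogen-bonded to the formyl group reacts more slowly, hence excess reagent and warming.

**Step 5**
Reactants: 7 geraniol
Product: 8 [(2R,3R)-3-methyl-3-(4-methylpent-3-enyl)oxiran-2-yl]methanol
Conditions: Ti(OiPr)4 (cat.), D-(−)-diethyl tartrate (cat.), t-BuOOH, 4 Å molecular sieves, CH2Cl2, −20 °C
Reagents that add atoms: tert-butyl hydroperoxide CC(C)(C)OO
Why: Sharpless asymmetric epoxidation; the titanium complex of D-(−)-diethyl tartrate delivers oxygen to the face of the allylic 2,3-alkene that gives the (2R,3R)-epoxide, which fixes the quaternary carbon that becomes C2 of ring B, and the 6,7-alkene, having no allylic hydroxyl, is left alone.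

**Step 6**
Reactants: 8 [(2R,3R)-3-methyl-3-(4-methylpent-3-enyl)oxiran-2-yl]methanol
Product: 9 (2R,3S)-3-(chloromethyl)-2-methyl-2-(4-methylpent-3-enyl)oxirane
Conditions: PPh3, CCl4, NaHCO3, reflux
Reagents that add atoms: carbon tetrachloride ClC(Cl)(Cl)Cl
Why: Appel chlorination converts the primary alcohol into the chloride under buffered, near-neutral conditions that spare the trisubstituted epoxide and touch neither stereocentre (the descriptor at the CH carbon changes only through the priority of the CH2Cl group).

**Step 7**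
Reactants: 9 (2R,3S)-3-(chloromethyl)-2-methyl-2-(4-methylpent-3-enyl)oxirane
Product: 11 (R)-3,7-dimethyloct-6-en-1-yn-3-ol, via chlorovinyl alkoxide 10 (not isolated)
Conditions: n-BuLi (3.1 equiv), THF, −78 → −20 °C; then aq. NH4Cl
Reagents that add atoms: none
Why: Base-induced fragmentation of a 2,3-epoxy chloride: deprotonation at the chloromethyl carbon opens the epoxide to chlorovinyl alkoxide 10, which loses HCl to the alkyne; the C–O bond at the quaternary carbon is never broken, so its configuration is kept.

**Step 8**
Reactants: 6 2-fluoro-3-iodo-4,6-bis(methoxymethoxy)benzaldehyde; 11 (R)-3,7-dimethyloct-6-en-1-yn-3-ol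
Product: 12 (R)-2-fluoro-3-(3-hydroxy-3,7-dimethyloct-6-en-1-ynyl)-4,6-bis(methoxymethoxy)benzaldehyde
Conditions: PdCl2(PPh3)2 (cat.), CuI (cat.), Et3N, THF, 50 °C
Reagents that add atoms: none
Why: Sonogashira coupling takes place at the C–I bond only (the C–F bond is inert to the catalyst) and tolerates the free tertiary alcohol and the aldehyde.

**Step 9**
Reactants: 12 (R)-2-fluoro-3-(3-hydroxy-3,7-dimethyloct-6-en-1-ynyl)-4,6-bis(methoxymethoxy)benzaldehyde
Product: 13 (R,Z)-2-fluoro-3-(3-hydroxy-3,7-dimethylocta-1,6-dienyl)-4,6-bis(methoxymethoxy)benzaldehyde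
Conditions: H2 (1 atm), Pd/CaCO3 poisoned with Pb(OAc)2, quinoline, EtOAc, rt, stopped after one equivalent of H2
Reagents that add atoms: none
Why: Lindlar-type semihydrogenation adds both hydrogens to one face of the alkyne and so gives the Z alkene, while the poisoned catalyst should spare the trisubstituted alkene, the aldehyde and the C–F bond.

**Step 10**
Reactants: 13 (R,Z)-2-fluoro-3-(3-hydroxy-3,7-dimethylocta-1,6-dienyl)-4,6-bis(methoxymethoxy)benzaldehyde
Product: 16 (R)-5,7-bis(methoxymethoxy)-2-methyl-2-(4-methylpent-3-enyl)-2H-chromene-8-carbaldehyde, via potassium alkoxide 14 (not isolated), via Meisenheimer adduct 15 (not isolated)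
Conditions: KH, 18-crown-6 (cat.), THF, 0 °C → rt, exclusion of light
Reagents that add atoms: none
Why: KH converts the tertiary alcohol into potassium alkoxide 14, which adds to the fluorine-bearing C8a to give Meisenheimer adduct 15 with the negative charge on C8 and the formyl oxygen, and loss of fluoride restores aromatic ring A (addition–elimination). The closest known reaction type is the intramolecular nucleophilic aromatic substitution of ortho-fluorobenzaldehydes by tethered alkoxides. Ring B closes in a 6-exo-trig mode at C8a, which the cis C3=C4 alkene makes possible by placing the alkoxide within reach of that carbon. No stereocentre is formed: only the O–H bond of the carbinol takes part, so the (R) configuration at C2 from step 5 is kept, and no allyl cation or ring-opened dienone that could scramble it lies on the path. The step needs substitution at C–F rather than at the methoxymethoxy-bearing carbon para to the formyl group, which the alkoxide can also reach through a six-membered ring; fluorine secures this because it accelerates the addition and is by far the better leaving group.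

**Step 11**
Reactants: 16 (R)-5,7-bis(methoxymethoxy)-2-methyl-2-(4-methylpent-3-enyl)-2H-chromene-8-carbaldehyde
Product: 17 (R,E)-{[5,7-bis(methoxymethoxy)-2-methyl-2-(4-methylpent-3-enyl)-2H-chromen-8-yl]methylidene}hydrazine
Conditions: N2H4·H2O (excess), EtOH, 60 °C, argon
Reagents that add atoms: hydrazine monohydrate NN.O
Why: Condensation of the aldehyde with excess hydrazine gives the hydrazone, the excess and the two ortho substituents disfavouring azine formation, and nothing else in the molecule reacts with hydrazine under argon.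

**Step 12**
Reactants: 17 (R,E)-{[5,7-bis(methoxymethoxy)-2-methyl-2-(4-methylpent-3-enyl)-2H-chromen-8-yl]methylidene}hydrazine
Product: 18 (R)-5,7-bis(methoxymethoxy)-2,8-dimethyl-2-(4-methylpent-3-enyl)-2H-chromene
Conditions: KOtBu, DMSO, rt → 60 °C, exclusion of light
Reagents that add atoms: none
Why: Wolff–Kishner reduction in its low-temperature KOtBu/DMSO form turns the former formyl carbon into the C8 methyl with base only, which the acetals, the alkenes and the aryl ether tolerate, at a temperature where electrocyclic opening of ring B is not expected.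

**Step 13**
Reactants: 19 (R)-2-methylbutanoic acid
Product: 21 (R)-N-methoxy-N,2-dimethylbutanamide, via acyl imidazole 20 (not isolated)
Conditions: CDI, CH2Cl2, rt; then MeNHOMe·HCl, rt
Reagents that add atoms: N,O-dimethylhydroxylamine hydrochloride CNOC.Cl
Why: Amide coupling through acyl imidazole 20 under near-neutral conditions offers no ketene pathway, so the α-stereocentre should pass unchanged into the Weinreb amide.

**Step 14**
Reactants: 18 (R)-5,7-bis(methoxymethoxy)-2,8-dimethyl-2-(4-methylpent-3-enyl)-2H-chromene; 21 (R)-N-methoxy-N,2-dimethylbutanamide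
Product: 24 (R)-1-[(R)-5,7-bis(methoxymethoxy)-2,8-dimethyl-2-(4-methylpent-3-enyl)-2H-chromen-6-yl]-2-methylbutan-1-one, via aryllithium 22 (not isolated), via lithium hemiaminal adduct 23 (not isolated)
Conditions: n-BuLi, THF, 0 °C; then 21, −78 → 0 °C; then aq. NH4Cl
Reagents that add atoms: none
Why: Directed ortho-metalation removes the C6 hydrogen between the two methoxymethoxy groups, and Weinreb ketone synthesis then gives the ketone, because the chelated adduct 23 stops a second addition and keeps the carbon next to the side-chain stereocentre non-enolisable until the quench.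

**Step 15**
Reactants: 24 (R)-1-[(R)-5,7-bis(methoxymethoxy)-2,8-dimethyl-2-(4-methylpent-3-enyl)-2H-chromen-6-yl]-2-methylbutan-1-one
Product: 25 (R)-1-[(R)-5,7-dihydroxy-2,8-dimethyl-2-(4-methylpent-3-enyl)-2H-chromen-6-yl]-2-methylbutan-1-one
Conditions: HCl (aq., 3 M), MeOH, rt, exclusion of light
Reagents that add atoms: none
Why: Acid-catalysed acetal cleavage frees both phenols, which flank the ketone and are therefore released under dilute acid at room temperature, conditions that should leave the C2–O1 ether, the side-chain alkene and the stereocentre next to the ketone untouched.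

**Step 16**
Reactants: 25 (R)-1-[(R)-5,7-dihydroxy-2,8-dimethyl-2-(4-methylpent-3-enyl)-2H-chromen-6-yl]-2-methylbutan-1-one
Product: 26 (R)-5-hydroxy-2,8,8-trimethyl-6-[(R)-2-methylbutanoyl]-2-(4-methylpent-3-enyl)-2H-chromen-7(8H)-one
Conditions: NaOMe, MeI (1.2 equiv), MeOH, 0 °C → rt; then dilute aq. HCl, 0 °C
Reagents that add atoms: iodomethane CI
Why: Dearomative C-methylation of an acylphloroglucinol anion: C8 is the only nucleophilic ring carbon that does not carry the acyl group, MeI in methanol favours carbon over oxygen, the new quaternary C8 bears two methyl groups and is no stereocentre, and the side-chain C–H should stay in place because its carbonyl is already part of the delocalised anion.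

**Compound list**

1 | 1-fluoro-3,5-dimethoxybenzene | COc1cc(F)cc(OC)c1 | starting material
2 | N-(2-fluoro-4,6-dimethoxybenzylidene)-N-methylmethanaminium chloride | C[N+](C)=Cc1c(F)cc(OC)cc1OC.[Cl-] | intermediate (not isolated)
3 | 2-fluoro-4,6-dimethoxybenzaldehyde | O=Cc1c(F)cc(OC)cc1OC | intermediate
4 | 2-fluoro-3-iodo-4,6-dimethoxybenzaldehyde | O=Cc1c(F)c(I)c(OC)cc1OC | intermediate
5 | 2-fluoro-4,6-dihydroxy-3-iodobenzaldehyde | O=Cc1c(F)c(I)c(O)cc1O | intermediate
6 | 2-fluoro-3-iodo-4,6-bis(methoxymethoxy)benzaldehyde | O=Cc1c(F)c(I)c(OCOC)cc1OCOC | intermediate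
7 | geraniol | CC(C)=CCC/C(C)=C/CO | starting material
8 | [(2R,3R)-3-methyl-3-(4-methylpent-3-enyl)oxiran-2-yl]methanol | OC[C@H]1O[C@]1(C)CCC=C(C)C | intermediate
9 | (2R,3S)-3-(chloromethyl)-2-methyl-2-(4-methylpent-3-enyl)oxirane | ClC[C@H]1O[C@]1(C)CCC=C(C)C | intermediate
10 | lithium (R)-1-chloro-3,7-dimethylocta-1,6-dien-3-olate (chloroalkene geometry not defined) | [Li+].[O-][C@](C)(CCC=C(C)C)C=CCl | intermediate (not isolated)
11 | (R)-3,7-dimethyloct-6-en-1-yn-3-ol | O[C@](C)(CCC=C(C)C)C#C | intermediate
12 | (R)-2-fluoro-3-(3-hydroxy-3,7-dimethyloct-6-en-1-ynyl)-4,6-bis(methoxymethoxy)benzaldehyde | O[C@](C)(CCC=C(C)C)C#Cc1c(F)c(C=O)c(OCOC)cc1OCOC | intermediate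
13 | (R,Z)-2-fluoro-3-(3-hydroxy-3,7-dimethylocta-1,6-dienyl)-4,6-bis(methoxymethoxy)benzaldehyde | O[C@](C)(CCC=C(C)C)/C=C\c1c(F)c(C=O)c(OCOC)cc1OCOC | intermediate
14 | potassium alkoxide of 13 | [K+].[O-][C@](C)(CCC=C(C)C)/C=C\c1c(F)c(C=O)c(OCOC)cc1OCOC | intermediate (not isolated)
15 | potassium salt of the 8a-fluoro Meisenheimer adduct (C8a configuration not defined) | [K+].[O-]C=C1C(OCOC)=CC(OCOC)=C2C=C[C@@](C)(CCC=C(C)C)OC12F | intermediate (not isolated)
16 | (R)-5,7-bis(methoxymethoxy)-2-methyl-2-(4-methylpent-3-enyl)-2H-chromene-8-carbaldehyde | COCOc1cc(OCOC)c2c(c1C=O)O[C@](C)(CCC=C(C)C)C=C2 | intermediate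
17 | (R,E)-{[5,7-bis(methoxymethoxy)-2-methyl-2-(4-methylpent-3-enyl)-2H-chromen-8-yl]methylidene}hydrazine | COCOc1cc(OCOC)c2c(c1/C=N/N)O[C@](C)(CCC=C(C)C)C=C2 | intermediate
18 | (R)-5,7-bis(methoxymethoxy)-2,8-dimethyl-2-(4-methylpent-3-enyl)-2H-chromene | COCOc1cc(OCOC)c2c(c1C)O[C@](C)(CCC=C(C)C)C=C2 | intermediate
19 | (R)-2-methylbutanoic acid | CC[C@@H](C)C(=O)O | starting material
20 | (R)-1-(imidazol-1-yl)-2-methylbutan-1-one | CC[C@@H](C)C(=O)n1ccnc1 | intermediate (not isolated)
21 | (R)-N-methoxy-N,2-dimethylbutanamide | CC[C@@H](C)C(=O)N(C)OC | intermediate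
22 | 6-lithio derivative of 18 | COCOc1c([Li])c(OCOC)c2c(c1C)O[C@](C)(CCC=C(C)C)C=C2 | intermediate (not isolated)
23 | lithium hemiaminal adduct of 22 and 21 (carbinol configuration not defined) | COCOc1c(C([O-])(N(C)OC)[C@H](C)CC)c(OCOC)c2c(c1C)O[C@](C)(CCC=C(C)C)C=C2.[Li+] | intermediate (not isolated)
24 | (R)-1-[(R)-5,7-bis(methoxymethoxy)-2,8-dimethyl-2-(4-methylpent-3-enyl)-2H-chromen-6-yl]-2-methylbutan-1-one | COCOc1c(C(=O)[C@H](C)CC)c(OCOC)c2c(c1C)O[C@](C)(CCC=C(C)C)C=C2 | intermediate
25 | (R)-1-[(R)-5,7-dihydroxy-2,8-dimethyl-2-(4-methylpent-3-enyl)-2H-chromen-6-yl]-2-methylbutan-1-one | Oc1c(C(=O)[C@H](C)CC)c(O)c2c(c1C)O[C@](C)(CCC=C(C)C)C=C2 | intermediate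
26 | (R)-5-hydroxy-2,8,8-trimethyl-6-[(R)-2-methylbutanoyl]-2-(4-methylpent-3-enyl)-2H-chromen-7(8H)-one | CC[C@@H](C)C(=O)C1=C(O)C2=C(O[C@](C)(CCC=C(C)C)C=C2)C(C)(C)C1=O | target

**Step count and risk**

Total step count: 16. Longest linear sequence: 12 steps (steps 1–4, 8–12 and 14–16, from compound 1).

The three steps most likely to fail:

Step 10 (ring B closure). The addition of the hindered tertiary alkoxide to the electron-rich ring A may be too slow, so that base-induced reactions at the formyl group or substitution at the para alkoxy carbon take over. The fallback forms the same O1–C8a bond by palladium-catalysed intramolecular C–O coupling of an aryl bromide; it sets out from alkynol 11 and comes back to the route at 16. Purchased 2-bromo-4,6-dimethoxybenzaldehyde F1 is iodinated (NIS, cat. TFA, MeCN) to 2-bromo-3-iodo-4,6-dimethoxybenzaldehyde F2, demethylated (BBr3, CH2Cl2) to 2-bromo-4,6-dihydroxy-3-iodobenzaldehyde F3 and protected (MOMCl, iPr2NEt) as 2-bromo-3-iodo-4,6-bis(methoxymethoxy)benzaldehyde F4. Sonogashira coupling with 11 at the C–I bond should give (R)-2-bromo-3-(3-hydroxy-3,7-dimethyloct-6-en-1-ynyl)-4,6-bis(methoxymethoxy)benzaldehyde F5, and semihydrogenation as in step 9 should give (R,Z)-2-bromo-3-(3-hydroxy-3,7-dimethylocta-1,6-dienyl)-4,6-bis(methoxymethoxy)benzaldehyde F6. Pd(OAc)2, 2-(di-tert-butylphosphino)-1,1'-binaphthyl and Cs2CO3 in toluene at 70 °C should then close ring B to 16; the tertiary alkoxide has no hydrogen on the carbinol carbon, so β-hydride elimination cannot compete, and the C2 configuration is again untouched.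

Step 14 (acylation at C6). The aryllithium flanked by two methoxymethoxy groups may act as a base toward the α-branched amide instead of adding to it, which would return 18 and enolised 21. The fallback replaces the addition by a palladium-catalysed acyl cross-coupling (Negishi-type acylation); it sets out from aryllithium 22 and acid 19 and comes back at 24. Compound 22 is transmetalated with ZnCl2 to [(R)-5,7-bis(methoxymethoxy)-2,8-dimethyl-2-(4-methylpent-3-enyl)-2H-chromen-6-yl]zinc chloride F7. This is coupled under Pd(PPh3)4 catalysis in THF at rt with (R)-2-methylbutanoyl chloride F8, made from 19 with (COCl)2 and cat. DMF in CH2Cl2. The neutral conditions should not enolise the acid chloride or the ketone.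

Step 12 (formyl to methyl). Loss of nitrogen from the electron-rich hydrazone anion may be too slow at temperatures that ring B tolerates, so that azine formation and base-induced decomposition compete. The fallback is a radical deoxygenation (Barton–McCombie); it sets out from aldehyde 16 and comes back at 18. NaBH4 in MeOH at 0 °C should give [(R)-5,7-bis(methoxymethoxy)-2-methyl-2-(4-methylpent-3-enyl)-2H-chromen-8-yl]methanol F9; NaH, CS2 and MeI in THF should give the O-benzylic S-methyl xanthate F10; Bu3SnH with cat. AIBN in toluene at 80 °C should give 18 through the stabilised benzylic radical.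

**Further compounds**

F1 | step 10 | 2-bromo-4,6-dimethoxybenzaldehyde (purchased) | O=Cc1c(Br)cc(OC)cc1OC
F2 | step 10 | 2-bromo-3-iodo-4,6-dimethoxybenzaldehyde | O=Cc1c(Br)c(I)c(OC)cc1OC
F3 | step 10 | 2-bromo-4,6-dihydroxy-3-iodobenzaldehyde | O=Cc1c(Br)c(I)c(O)cc1O
F4 | step 10 | 2-bromo-3-iodo-4,6-bis(methoxymethoxy)benzaldehyde | O=Cc1c(Br)c(I)c(OCOC)cc1OCOC
F5 | step 10 | (R)-2-bromo-3-(3-hydroxy-3,7-dimethyloct-6-en-1-ynyl)-4,6-bis(methoxymethoxy)benzaldehyde | O[C@](C)(CCC=C(C)C)C#Cc1c(Br)c(C=O)c(OCOC)cc1OCOC
F6 | step 10 | (R,Z)-2-bromo-3-(3-hydroxy-3,7-dimethylocta-1,6-dienyl)-4,6-bis(methoxymethoxy)benzaldehyde | O[C@](C)(CCC=C(C)C)/C=C\c1c(Br)c(C=O)c(OCOC)cc1OCOC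
F7 | step 14 | [(R)-5,7-bis(methoxymethoxy)-2,8-dimethyl-2-(4-methylpent-3-enyl)-2H-chromen-6-yl]zinc chloride | COCOc1c([Zn]Cl)c(OCOC)c2c(c1C)O[C@](C)(CCC=C(C)C)C=C2
F8 | step 14 | (R)-2-methylbutanoyl chloride | CC[C@@H](C)C(=O)Cl
F9 | step 12 | [(R)-5,7-bis(methoxymethoxy)-2-methyl-2-(4-methylpent-3-enyl)-2H-chromen-8-yl]methanol | COCOc1cc(OCOC)c2c(c1CO)O[C@](C)(CCC=C(C)C)C=C2
F10 | step 12 | O-{[(R)-5,7-bis(methoxymethoxy)-2-methyl-2-(4-methylpent-3-enyl)-2H-chromen-8-yl]methyl} S-methyl dithiocarbonate | COCOc1cc(OCOC)c2c(c1COC(=S)SC)O[C@](C)(CCC=C(C)C)C=C2
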